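**Plan**

- Locants follow the iridoid skeleton: C1 acetal carbon, O2, C3, C4, ring-fusion C5 and C9, C6–C7–C8 in the five-membered ring, C10 on C8, C11 on C4.
- Retrosynthesis: the two ester C–O bonds (at C1 and C7) and the C4–C11 bond are cut first. Then C5–C6 and C7–C8 are cut in one operation, leaving acetaldehyde and a pyranone that comes from a furan.
- Enabling feature: C7/C8 carry vicinal oxygens, which at the C7-ketone level is an acyloin, and C5 lies β to C8 through C9. With C4 as a ketone the six-membered ring holds a C4(=O)–C5=C9–C8(=O) ene-dione that takes up acetaldehyde by conjugate addition at C5 and benzoin closure onto C8.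
- Forward order: furan → pyranone ring (Achmatowicz) → cyclopentane ring annulated in the cascade → C7 reduction and ester → C4 enol triflate → C1 ester → C11 → desilylation.
- Stereochemistry: C1 from a catalyst-controlled dynamic kinetic acylation, then kept throughout. C5 is set anti to the C1 ether. C9 and C8 are funnelled thermodynamically in the cascade. C7 comes from hydride delivery directed by the C8 hydroxyl.

Key step: step 6

Assumption: (S)-benzotetramisole is taken to acylate the (R)-lactol; the mirror-image catalyst would be used where the sense is the opposite. The prolinol catalyst is used as the enantiomer that is the matched partner of the C1 acetal.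

**Step 1**
Reactants: 1 4-bromofuran-2-carbaldehyde
Product: 2 (4-bromofuran-2-yl)methanol
Conditions: NaBH4, MeOH, 0 °C
Reagents that add atoms: none
Why: Chemoselective borohydride reduction of the aldehyde; the heteroaryl bromide is untouched.

**Step 2**
Reactants: 2 (4-bromofuran-2-yl)methanol; 3 2-[(tert-butyldimethylsilyl)oxy]-N-methoxy-N-methylacetamide
Product: 5 2-[(tert-butyldimethylsilyl)oxy]-1-[5-(hydroxymethyl)furan-3-yl]ethan-1-one, via lithium (4-lithiofuran-2-yl)methanolate 4 (not isolated)
Conditions: n-BuLi (2.1 equiv), THF, −78 °C; then 3, −78 → −40 °C; aq. NH4Cl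
Reagents that add atoms: none
Why: Deprotonation of the alcohol and bromine–lithium exchange give the 4-lithiofuran, whose acylation stops at the ketone through the chelated tetrahedral intermediate (Weinreb ketone synthesis).

**Step 3**
Reactants: 5 2-[(tert-butyldimethylsilyl)oxy]-1-[5-(hydroxymethyl)furan-3-yl]ethan-1-one
Product: 6 rac-5-{[(tert-butyldimethylsilyl)oxy]acetyl}-6-hydroxy-2H-pyran-3(6H)-one
Conditions: mCPBA, CH2Cl2, 0 → 23 °C
Reagents that add atoms: 3-chloroperoxybenzoic acid, OOC(=O)c1cccc(Cl)c1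
Why: Achmatowicz rearrangement: oxidation of the furan bond that carries the carbinol, then ring expansion, gives the six-membered lactol in which the C5=C9 alkene lies between the C4 and C8 ketones.

**Step 4**
Reactants: 6 rac-5-{[(tert-butyldimethylsilyl)oxy]acetyl}-6-hydroxy-2H-pyran-3(6H)-one
Product: 7 (2S)-3-{[(tert-butyldimethylsilyl)oxy]acetyl}-5-oxo-5,6-dihydro-2H-pyran-2-yl benzoate
Conditions: benzoic anhydride, (S)-benzotetramisole (5 mol %), i-Pr2NEt, CHCl3, −20 °C
Reagents that add atoms: benzoic anhydride, O=C(OC(=O)c1ccccc1)c1ccccc1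
Why: Isothiourea-catalysed dynamic kinetic acylation: the lactol enantiomers interconvert by ring opening and the chiral acyl-ammonium benzoylates one of them, which sets C1.

**Step 5**
Reactants: 7 (2S)-3-{[(tert-butyldimethylsilyl)oxy]acetyl}-5-oxo-5,6-dihydro-2H-pyran-2-yl benzoate
Product: 8 (6R)-5-{[(tert-butyldimethylsilyl)oxy]acetyl}-6-[(4-methoxybenzyl)oxy]-2H-pyran-3(6H)-one
Conditions: 4-methoxybenzyl alcohol, Pd2(dba)3·CHCl3 (2.5 mol %), PPh3 (10 mol %), CH2Cl2, 0 °C
Reagents that add atoms: 4-methoxybenzyl alcohol, COc1ccc(CO)cc1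
Why: Tsuji–Trost substitution with an oxygen nucleophile: zerovalent palladium ionises the allylic benzoate anti and the alcohol adds anti to the metal at the acetal terminus, so C1 is retained by double inversion (the descriptor changes only through the priority rules) and the base-labile acyloxy group is exchanged for a robust ether.

**Step 6**
Reactants: 8 (6R)-5-{[(tert-butyldimethylsilyl)oxy]acetyl}-6-[(4-methoxybenzyl)oxy]-2H-pyran-3(6H)-one; 9 acetaldehyde
Product: 11 (1R,5S,8R,9S)-8-hydroxy-1-[(4-methoxybenzyl)oxy]-8-{[(tert-butyldimethylsilyl)oxy]methyl}-cis-hexahydrocyclopenta[c]pyran-4,7-dione (ketol; iridoid locants), via keto aldehyde 10 (not isolated)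
Conditions: 9 (5 equiv), α,α-diphenylprolinol trimethylsilyl ether (20 mol %, enantiomer matched to 8), 4-nitrophenol (20 mol %), 1,4-dioxane, 4 °C; then 2-(pentafluorophenyl)-6,7-dihydro-5H-pyrrolo[2,1-c][1,2,4]triazol-2-ium tetrafluoroborate (20 mol %), NaOAc (30 mol %), 23 °C
Reagents that add atoms: none
Why: The amine turns acetaldehyde into its enamine, which adds to C5, the only unsubstituted terminus of the C4(=O)–C5=C9–C8(=O) ene-dione, to give keto aldehyde 10; the triazolylidene then converts the aldehyde into a Breslow acyl-anion equivalent that adds to the C8 ketone (crossed intramolecular benzoin). The closest known reaction type is the enamine/carbene Michael–benzoin cascade of aliphatic aldehydes with 4-oxo-enones to 2-hydroxycyclopentanones. The ring C5–C6–C7–C8–C9 closes by 5-exo-trig attack of C7 on the C8 carbonyl, and the C4 ketone cannot compete because that would need a four-membered ring. C5 is set by attack anti to the pseudo-axial C1 ether; C9 is epimerisable α to the C8 ketone and only the epimer with the acyl group cis to the C5 side chain can cyclise, so the ring fusion is funnelled to cis; C8 is set in the reversible benzoin step, which should place CH2OTBS on the convex face and the hydroxyl on the concave face next to the C4 carbonyl. The step needs the enamine addition to precede carbene chemistry (a Stetter-type addition of acetaldehyde) and the C9 enolate not to expel the acetal oxygen; adding the azolium salt only after the conjugate addition and buffering with the phenol should secure both.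

**Step 7**
Reactants: 11 ketol (1R,5S,8R,9S)
Product: 12 (1R,5S,7S,8R,9S)-7,8-dihydroxy-1-[(4-methoxybenzyl)oxy]-8-{[(tert-butyldimethylsilyl)oxy]methyl}-cis-hexahydrocyclopenta[c]pyran-4(1H)-one (7,8-trans diol)
Conditions: Me4NBH(OAc)3, MeCN/AcOH (1:1), −30 °C
Reagents that add atoms: none
Why: Hydroxyl-directed (Evans–Saksena) reduction: the C8 hydroxyl binds boron and delivers hydride to the concave face of C7, which gives the 7,8-trans diol, while the C4 ketone, which has no α-hydroxyl, should be left.

**Step 8**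
Reactants: 13 (E)-4-hydroxycinnamic acid (p-coumaric acid)
Product: 15 (E)-4-[(tert-butyldimethylsilyl)oxy]cinnamic acid, via bis-silyl compound 14 (not isolated)
Conditions: TBSCl (2.3 equiv), imidazole, DMF, 23 °C; then AcOH/THF/H2O, 23 °C
Reagents that add atoms: tert-butyldimethylsilyl chloride, CC(C)(C)[Si](C)(C)Cl
Why: Exhaustive silylation followed by selective hydrolysis of the labile silyl ester leaves only the phenol protected.

**Step 9**
Reactants: 12 7,8-trans diol; 15 (E)-4-[(tert-butyldimethylsilyl)oxy]cinnamic acid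
Product: 16 (1R,5S,7S,8R,9S)-7-O-[(E)-4-(tert-butyldimethylsilyloxy)cinnamoyl] ester of 12
Conditions: EDC·HCl, DMAP, CH2Cl2, 0 → 23 °C
Reagents that add atoms: none
Why: Steglich-type carbodiimide esterification acylates the only secondary hydroxyl with retention at C7; the tertiary C8 hydroxyl does not react.

**Step 10**
Reactants: 16 C7 ester, C4 ketone
Product: 17 (1R,5S,7S,8R,9S)-C3=C4 enol triflate of 16 (4-trifluoromethanesulfonyloxy-1,5,6,7,8,9-hexahydrocyclopenta[c]pyran)
Conditions: KN(SiMe3)2 (2.2 equiv), THF, −78 °C; then N-(5-chloropyridin-2-yl)bis(trifluoromethanesulfonimide), −78 °C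
Reagents that add atoms: N-(5-chloropyridin-2-yl)bis(trifluoromethanesulfonimide), O=S(=O)(N(c1ccc(Cl)cn1)S(=O)(=O)C(F)(F)F)C(F)(F)F
Why: Kinetic deprotonation of the C4 ketone at the unhindered C3 methylene, not at the ring-fusion methine C5, and O-sulfonylation of the enolate give the enol triflate; the trans-disposed C8 alkoxide cannot reach the C7 ester.

**Step 11**
Reactants: 17 enol triflate, 1-O-(4-methoxybenzyl) acetal
Product: 18 (1R,5S,7S,8R,9S)-lactol (1-hydroxy analogue of 17)
Conditions: DDQ, CH2Cl2/pH 7 phosphate buffer (10:1), 0 → 23 °C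
Reagents that add atoms: none
Why: Oxidative cleavage of the 4-methoxybenzyl acetal by DDQ frees the lactol without breaking the C1–O bond, so C1 keeps its configuration; the electron-poor enol triflate is inert to the oxidant.

**Step 12**
Reactants: 18 lactol; 19 3-methylbutanoyl chloride (isovaleryl chloride)
Product: 20 (1S,5S,7S,8R,9S)-1-O-(3-methylbutanoyl) enol triflate
Conditions: pyridine, DMAP (cat.), CH2Cl2, −20 °C
Reagents that add atoms: none
Why: Acylation of the hemiacetal hydroxyl, the only reactive hydroxyl present, gives the acyl acetal with the ester anti to the C9–C8 bond, the configuration already in place and also the anomerically favoured one.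

**Step 13**
Reactants: 20 1-O-(3-methylbutanoyl) enol triflate; 21 (tributylstannyl)methanol
Product: 22 luzonoid A 10-O,4'-O-bis(tert-butyldimethylsilyl) ether
Conditions: Pd(PPh3)4 (10 mol %), LiCl, 1,4-dioxane, 90 °C
Reagents that add atoms: none
Why: Stille cross-coupling of the enol triflate with the hydroxymethylstannane installs C11 at the alcohol oxidation level under neutral conditions that spare both esters.

**Step 14**
Reactants: 22 luzonoid A bis-silyl ether
Product: 23 luzonoid A
Conditions: HF·pyridine, pyridine, THF, 0 → 23 °C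
Reagents that add atoms: none
Why: Buffered fluoride cleaves both silyl ethers and leaves the acyl acetal, the enol ether and the esters; the trans arrangement at C7/C8 blocks acyl migration.

**Compound list**

1 | 4-bromofuran-2-carbaldehyde | O=Cc1cc(Br)co1 | starting material
2 | (4-bromofuran-2-yl)methanol | OCc1cc(Br)co1 | intermediate
3 | 2-[(tert-butyldimethylsilyl)oxy]-N-methoxy-N-methylacetamide | CON(C)C(=O)CO[Si](C)(C)C(C)(C)C | starting material
4 | lithium (4-lithiofuran-2-yl)methanolate | [Li]OCc1cc([Li])co1 | intermediate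
5 | 2-[(tert-butyldimethylsilyl)oxy]-1-[5-(hydroxymethyl)furan-3-yl]ethan-1-one | OCc1cc(C(=O)CO[Si](C)(C)C(C)(C)C)co1 | intermediate
6 | rac-5-{[(tert-butyldimethylsilyl)oxy]acetyl}-6-hydroxy-2H-pyran-3(6H)-one | O=C1COC(O)C(C(=O)CO[Si](C)(C)C(C)(C)C)=C1 | intermediate
7 | (2S)-3-{[(tert-butyldimethylsilyl)oxy]acetyl}-5-oxo-5,6-dihydro-2H-pyran-2-yl benzoate | O=C(O[C@@H]1OCC(=O)C=C1C(=O)CO[Si](C)(C)C(C)(C)C)c1ccccc1 | intermediate
8 | (6R)-5-{[(tert-butyldimethylsilyl)oxy]acetyl}-6-[(4-methoxybenzyl)oxy]-2H-pyran-3(6H)-one | COc1ccc(CO[C@@H]2OCC(=O)C=C2C(=O)CO[Si](C)(C)C(C)(C)C)cc1 | intermediate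
9 | acetaldehyde | CC=O | starting material
10 | keto aldehyde: (1R,5S,9R)-tetrahydropyran-4-one with OCH2Ar at C1, CH2CHO at C5 and silyloxyacetyl at C9, the two side chains cis and both trans to the C1 ether | COc1ccc(CO[C@@H]2OCC(=O)[C@@H](CC=O)[C@H]2C(=O)CO[Si](C)(C)C(C)(C)C)cc1 | intermediate
11 | ketol: (1R,5S,8R,9S)-8-hydroxy-1-[(4-methoxybenzyl)oxy]-8-{[(tert-butyldimethylsilyl)oxy]methyl}-cis-hexahydrocyclopenta[c]pyran-4,7-dione | COc1ccc(CO[C@@H]2OCC(=O)[C@H]3CC(=O)[C@](O)(CO[Si](C)(C)C(C)(C)C)[C@@H]23)cc1 | intermediate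
12 | (1R,5S,7S,8R,9S)-7,8-trans diol, C4 ketone | COc1ccc(CO[C@@H]2OCC(=O)[C@H]3C[C@H](O)[C@](O)(CO[Si](C)(C)C(C)(C)C)[C@@H]23)cc1 | intermediate
13 | (E)-4-hydroxycinnamic acid | OC(=O)/C=C/c1ccc(O)cc1 | starting material
14 | tert-butyldimethylsilyl (E)-4-[(tert-butyldimethylsilyl)oxy]cinnamate | CC(C)(C)[Si](C)(C)OC(=O)/C=C/c1ccc(O[Si](C)(C)C(C)(C)C)cc1 | intermediate
15 | (E)-4-[(tert-butyldimethylsilyl)oxy]cinnamic acid | OC(=O)/C=C/c1ccc(O[Si](C)(C)C(C)(C)C)cc1 | intermediate
16 | (1R,5S,7S,8R,9S)-7-O-[(E)-4-(tert-butyldimethylsilyloxy)cinnamoyl] ester of 12 | COc1ccc(CO[C@@H]2OCC(=O)[C@H]3C[C@H](OC(=O)/C=C/c4ccc(O[Si](C)(C)C(C)(C)C)cc4)[C@](O)(CO[Si](C)(C)C(C)(C)C)[C@@H]23)cc1 | intermediate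
17 | (1R,5S,7S,8R,9S)-C3=C4 enol triflate of 16 | COc1ccc(CO[C@@H]2OC=C(OS(=O)(=O)C(F)(F)F)[C@H]3C[C@H](OC(=O)/C=C/c4ccc(O[Si](C)(C)C(C)(C)C)cc4)[C@](O)(CO[Si](C)(C)C(C)(C)C)[C@@H]23)cc1 | intermediate
18 | (1R,5S,7S,8R,9S)-lactol (1-hydroxy enol triflate) | O[C@@H]1OC=C(OS(=O)(=O)C(F)(F)F)[C@H]2C[C@H](OC(=O)/C=C/c3ccc(O[Si](C)(C)C(C)(C)C)cc3)[C@](O)(CO[Si](C)(C)C(C)(C)C)[C@@H]12 | intermediate
19 | 3-methylbutanoyl chloride | CC(C)CC(=O)Cl | starting material
20 | (1S,5S,7S,8R,9S)-1-O-(3-methylbutanoyl) enol triflate | CC(C)CC(=O)O[C@@H]1OC=C(OS(=O)(=O)C(F)(F)F)[C@H]2C[C@H](OC(=O)/C=C/c3ccc(O[Si](C)(C)C(C)(C)C)cc3)[C@](O)(CO[Si](C)(C)C(C)(C)C)[C@@H]12 | intermediate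
21 | (tributylstannyl)methanol | CCCC[Sn](CCCC)(CCCC)CO | starting material
22 | luzonoid A 10-O,4'-O-bis(tert-butyldimethylsilyl) ether, (1S,5S,7S,8R,9S) | CC(C)CC(=O)O[C@@H]1OC=C(CO)[C@H]2C[C@H](OC(=O)/C=C/c3ccc(O[Si](C)(C)C(C)(C)C)cc3)[C@](O)(CO[Si](C)(C)C(C)(C)C)[C@@H]12 | intermediate
23 | luzonoid A, (1S,5S,7S,8R,9S) | CC(C)CC(=O)O[C@@H]1OC=C(CO)[C@H]2C[C@H](OC(=O)/C=C/c3ccc(O)cc3)[C@](O)(CO)[C@@H]12 | target

**Step count**

Total: 14 steps. Longest linear sequence: 13 steps (steps 1–7 and 9–14, from 4-bromofuran-2-carbaldehyde).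

**Steps most likely to fail**

Step 6. The carbene may engage acetaldehyde and add it to the ene-dione in a Stetter sense, the C9 enolate formed in the conjugate addition may expel the acetal oxygen, or the reversible benzoin step may give poor control at C8. Fallback: setting out from 8, the conjugate addition is run with the amine catalyst alone and keto aldehyde 10 is isolated. The ring is then closed reductively by a pinacol cyclisation with samarium diiodide (SmI2, THF, t-BuOH, −78 °C), in which the aldehyde ketyl adds to the C8 ketone through a samarium-bridged array and gives the cis-7,8-diol F1. Oxidation of the secondary carbinol alone with Dess–Martin periodinane comes back to ketol 11.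

Step 10. Enolate formation may lose out to attack of the amide base or of the C8 alkoxide on the ester groups, to O-sulfonylation of the alkoxide, or to deprotonation at C5. Fallback: the enol triflate is made before the ester is in place. Setting out from diol 12, both hydroxyls are capped (TMSOTf, 2,6-lutidine, CH2Cl2, −78 °C) to give the bis(trimethylsilyl) ether F2. The same base and triflimide then give the enol triflate F3, K2CO3 in methanol at 0 °C removes the two trimethylsilyl groups to give the diol triflate F4, and carbodiimide esterification with acid 15 comes back to 17.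

Step 13. Transmetallation of the hydroxymethylstannane may be slow at the temperature that the acyl acetal and the product enol ether tolerate, so that protodestannylation and decomposition outrun coupling. Fallback: setting out from 20, C11 is brought in as carbon monoxide. Palladium-catalysed reductive carbonylation (Pd(PPh3)4, CO, Bu3SnH, LiCl, THF, 50 °C) gives the C11 aldehyde F5, a vinylogous formate. Luche reduction (NaBH4, CeCl3·7H2O, MeOH, −78 °C), selective for the aldehyde over the esters, comes back to 22.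

**Further compounds**

F1 | step 6 | (1R,5S,7R,8R,9S)-7,8-cis diol, C4 ketone (C7 epimer of 12) | COc1ccc(CO[C@@H]2OCC(=O)[C@H]3C[C@@H](O)[C@](O)(CO[Si](C)(C)C(C)(C)C)[C@@H]23)cc1
F2 | step 10 | 7,8-bis(trimethylsilyl) ether of 12 | COc1ccc(CO[C@@H]2OCC(=O)[C@H]3C[C@H](O[Si](C)(C)C)[C@](O[Si](C)(C)C)(CO[Si](C)(C)C(C)(C)C)[C@@H]23)cc1
F3 | step 10 | C3=C4 enol triflate of F2 | COc1ccc(CO[C@@H]2OC=C(OS(=O)(=O)C(F)(F)F)[C@H]3C[C@H](O[Si](C)(C)C)[C@](O[Si](C)(C)C)(CO[Si](C)(C)C(C)(C)C)[C@@H]23)cc1
F4 | step 10 | 7,8-diol enol triflate | COc1ccc(CO[C@@H]2OC=C(OS(=O)(=O)C(F)(F)F)[C@H]3C[C@H](O)[C@](O)(CO[Si](C)(C)C(C)(C)C)[C@@H]23)cc1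
F5 | step 13 | C11 aldehyde (4-formyl analogue of 22) | CC(C)CC(=O)O[C@@H]1OC=C(C=O)[C@H]2C[C@H](OC(=O)/C=C/c3ccc(O[Si](C)(C)C(C)(C)C)cc3)[C@](O)(CO[Si](C)(C)C(C)(C)C)[C@@H]12
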